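**Plan**
- Retrosynthetic cuts, in order: C11=C13 (methylenation), C1=C2 (ring-closing metathesis), C3–C4 (alkenyl–aldehyde coupling), the C8 tiglate, then the lactone bond C7–C11, the C6–O ester bond and the C7–C8 epoxide, leaving an acyclic C1–C10 chain.
- Forward: (S)-2-methylglycidol (C10) → dienol → enal → propynyl carbinol → (Z)-iodoalkene → epoxide; the γ-lactone closes first (step 9), the ten-membered carbocycle second (step 12), the exocyclic methylene last; no protecting groups.
- Enabling feature: C7 bears C11 and lies between two oxygen-bearing carbons, C6 (lactone oxygen) and C8 (ester oxygen), with all three substituents syn. That pattern is a trans-7,8-epoxide opened at C7, with inversion, by a carbanion held on O6, which closes the ring O–C12–C11–C7–C6.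
- The phosphonate on C11 is the activating group for this closure and leaves in the last step, where it delivers the methylene.
- Stereochemistry: C10 from the glycidol; C7/C8 from a tartrate-controlled epoxidation; C6 by Mitsunobu inversion; C7 by SN2 inversion in the key step; C3 by a ligand-controlled chromium addition; Z-C4=C5 by trans-hydroalumination/iodination; Z-C1=C2 by ring strain.

Key step: step 9

Remark: locants C1–C13 are those of the germacranolide skeleton of the target (ring C1–C10, lactone C6–O–C12(=O)–C11–C7, C13 the methylene). CIP labels at C6 and C7 also change along the route with substituent priority. (S)-2-Methylglycidol is taken as a purchasable building block.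

Step 1
Reactants: 1 (S)-2-methylglycidol; 2 vinylmagnesium bromide
Product: 3 (2R)-2-methylpent-4-ene-1,2-diol
Conditions: 2 (3 equiv), CuI (10 mol%), THF, −30 to 0 °C; aq. NH4Cl
Reagents that add atoms: vinylmagnesium bromide (2), C=C[Mg]Br
Why: Copper-catalysed Grignard opening of the 2,2-disubstituted epoxide at its CH2 terminus should leave the quaternary centre (C10) untouched, and Payne rearrangement of the alkoxide is degenerate here.

Step 2
Reactants: 3 (2R)-2-methylpent-4-ene-1,2-diol
Product: 4 (2R)-2-hydroxy-2-methylpent-4-enal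
Conditions: SO3·pyridine, DMSO, iPr2NEt, CH2Cl2, 0 °C; used crude
Reagents that add atoms: none
Why: Parikh–Doering oxidation should touch only the primary alcohol, since the tertiary carbinol cannot be oxidised and the quaternary α-carbon cannot epimerise.

Step 3
Reactants: 4 (2R)-2-hydroxy-2-methylpent-4-enal; 5 methyltriphenylphosphonium bromide
Product: 6 (3R)-3-methylhexa-1,5-dien-3-ol
Conditions: 5 (2.5 equiv), KOtBu (2.4 equiv), THF, 0 °C; then 4, 0 °C to rt
Reagents that add atoms: methyltriphenylphosphonium bromide (5), C[P+](c1ccccc1)(c1ccccc1)c1ccccc1.[Br-]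
Why: Wittig methylenation with excess ylide should tolerate the free tertiary hydroxyl and gives the vinyl group that becomes C1=C2.

Step 4
Reactants: 6 (3R)-3-methylhexa-1,5-dien-3-ol; 7 (E)-crotonaldehyde
Product: 8 (2E,5R)-5-hydroxy-5-methylhepta-2,6-dienal
Conditions: 7 (3 equiv), second-generation Hoveyda–Grubbs catalyst (3 mol%), CH2Cl2, 40 °C
Reagents that add atoms: crotonaldehyde (7), C/C=C/C=O
Why: Olefin cross-metathesis should engage the unhindered allyl terminus in preference to the vinyl group on the quaternary carbinol and give the E enal.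

Step 5
Reactants: 8 (2E,5R)-5-hydroxy-5-methylhepta-2,6-dienal; 9 1-propynylmagnesium bromide
Product: 10 (3R,5E)-3-methyldeca-1,5-dien-8-yne-3,7-diol (both C7 epimers)
Conditions: 9 (2.3 equiv), THF, −78 to 0 °C; aq. NH4Cl
Reagents that add atoms: 1-propynylmagnesium bromide (9), CC#C[Mg]Br
Why: 1,2-Addition of the alkynyl Grignard reagent to the enal builds the carbinol that becomes C6, and no control is expected at this centre, which is sorted in step 7.

Step 6
Reactants: 10 (3R,5E)-3-methyldeca-1,5-dien-8-yne-3,7-diol (both C7 epimers)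
Product: 12 (3R,5E,8Z)-9-iodo-3-methyldeca-1,5,8-triene-3,7-diol (both C7 epimers), via cyclic alkenylalanate 11 (not isolated)
Conditions: NaAlH2(OCH2CH2OMe)2 (3.5 equiv), THF, 0 °C to rt; then I2 (4 equiv), −78 to 0 °C
Reagents that add atoms: iodine, II
Why: Hydroxyl-directed trans-hydroalumination of the propargylic alcohol puts aluminium on the distal alkyne carbon (C4) cis to the carbinol in a five-membered alanate, and iodinolysis with retention should give the Z iodoalkene while the other alkenes stay untouched.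

Step 7
Reactants: 12 (3R,5E,8Z)-9-iodo-3-methyldeca-1,5,8-triene-3,7-diol (both C7 epimers)
Product: 13 (3R,5R,6R,7R,8Z)-5,6-epoxy-9-iodo-3-methyldeca-1,8-diene-3,7-diol
Conditions: Ti(OiPr)4 (20 mol%), D-(−)-diisopropyl tartrate (24 mol%), tBuOOH (0.55 equiv), 4 Å sieves, CH2Cl2, −20 °C
Reagents that add atoms: tert-butyl hydroperoxide, CC(C)(C)OO
Why: Sharpless kinetic resolution with the D-tartrate should epoxidise the E alkene of the 7S epimer only, giving the trans-epoxide erythro to the carbinol, while the 7R epimer stays behind and is separated; the iodoalkene and the vinyl group on the tertiary carbinol are too slow to compete.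

Step 8
Reactants: 13 (3R,5R,6R,7R,8Z)-5,6-epoxy-9-iodo-3-methyldeca-1,8-diene-3,7-diol; 14 diethylphosphonoacetic acid
Product: 15 (3R,5R,6S,7S,8Z)-5,6-epoxy-3-hydroxy-9-iodo-3-methyldeca-1,8-dien-7-yl 2-(diethoxyphosphoryl)acetate
Conditions: 14 (1.5 equiv), PPh3 (1.6 equiv), DIAD (1.6 equiv), toluene, 0 °C to rt
Reagents that add atoms: diethylphosphonoacetic acid (14), OC(=O)CP(=O)(OCC)OCC
Why: Mitsunobu esterification inverts the secondary carbinol (C6) by SN2, turning the erythro into the threo epoxy ester and attaching the tether in the same operation, while the tertiary alcohol does not react.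

Step 9
Reactants: 15 (3R,5R,6S,7S,8Z)-5,6-epoxy-3-hydroxy-9-iodo-3-methyldeca-1,8-dien-7-yl 2-(diethoxyphosphoryl)acetate
Product: 17 diethyl {(4R,5R)-4-[(1R,3R)-1,3-dihydroxy-3-methylpent-4-en-1-yl]-5-[(1Z)-2-iodoprop-1-en-1-yl]-2-oxooxolan-3-yl}phosphonate (C3 epimers), via lithium phosphonoenolate 16 (not isolated)
Conditions: LiN(SiMe3)2 (1.05 equiv), THF, −78 °C to rt; AcOH, 0 °C
Reagents that add atoms: none
Why: Proposed new method: deprotonation gives the phosphoryl-stabilised carbanion 16, whose carbon C11 attacks the epoxide carbon C7 from the side opposite the C7–O bond and closes the γ-lactone; the freed C8 alkoxide is then protonated by the acidic α-phosphono lactone, so the product rests as its unreactive phosphonoenolate until the quench. The closest known reactions are the intermolecular opening of epoxides by phosphonoacetate anions, the epoxynitrile cyclisation, and the telescoped intramolecular Michael/olefination of phosphonoacetate esters, which closes the same O–C12–C11 unit onto a carbon electrophile. The ring closes 5-exo-tet, and because the exocyclic P=O carries the charge, the ring carbonyl need not lie in the enolate plane, which should lift the usual bar on five-membered enolate-endo alkylation. C7 is set by SN2 inversion (C11 ends syn to O6 and to O8), C8 keeps the epoxide oxygen with retention, and C11 is left epimeric because it becomes sp2 in step 13. The step needs C-alkylation at C7 in preference to attack at C8 (six-membered, endo) and to O-alkylation through the ester carbonyl; the exo preference of epoxide openings, the threo trans-epoxide geometry and a tight lithium chelate between P=O and C=O are relied on, and staying at or below rt avoids phosphoryl transfer to the C8 alkoxide (Wadsworth–Emmons cyclopropanation).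

Step 10
Reactants: 17 diethyl {(4R,5R)-4-[(1R,3R)-1,3-dihydroxy-3-methylpent-4-en-1-yl]-5-[(1Z)-2-iodoprop-1-en-1-yl]-2-oxooxolan-3-yl}phosphonate; 18 tigloyl chloride
Product: 19 (1R,3R)-1-{(2R,3R)-4-(diethoxyphosphoryl)-2-[(1Z)-2-iodoprop-1-en-1-yl]-5-oxooxolan-3-yl}-3-hydroxy-3-methylpent-4-en-1-yl (2E)-2-methylbut-2-enoate
Conditions: 18 (1.5 equiv), pyridine, DMAP (10 mol%), CH2Cl2, 0 °C to rt
Reagents that add atoms: tigloyl chloride (18), ClC(=O)/C(C)=C/C
Why: Acylation should take the secondary C8 hydroxyl and leave the tertiary C10 hydroxyl, and the weak base keeps the phosphonolactone protonated and the lactone on O6.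

Step 11
Reactants: 19 (the iodoalkene tiglate); 20 acrolein
Product: 21 (1R,3R)-1-{(2S,3R)-4-(diethoxyphosphoryl)-2-[(1Z,3R)-3-hydroxy-2-methylpenta-1,4-dien-1-yl]-5-oxooxolan-3-yl}-3-hydroxy-3-methylpent-4-en-1-yl (2E)-2-methylbut-2-enoate
Conditions: CrCl2 (4 equiv), NiCl2 (2 mol%), chiral oxazoline–sulfonamide ligand (4.4 equiv), Et3N (4.4 equiv), 20 (3 equiv), THF, rt
Reagents that add atoms: acrolein (20), C=CC=O
Why: In this Nozaki–Hiyama–Kishi coupling the alkenyl iodide is transferred through nickel to trivalent chromium with retention of the Z geometry and adds 1,2 to the aldehyde in the presence of esters, lactone and free hydroxyls, and the new C3 carbinol is set by the chromium-bound chiral ligand, whose antipode is chosen for 3R.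

Step 12
Reactants: 21 (the diene with vinyl groups on C3 and C10)
Product: 22 diethyl {(3aR,4R,6R,7Z,9R,10Z,11aS)-6,9-dihydroxy-6,10-dimethyl-4-{[(2E)-2-methylbut-2-enoyl]oxy}-2-oxo-2,3,3a,4,5,6,9,11a-octahydrocyclodeca[b]furan-3-yl}phosphonate (C3 epimers)
Conditions: second-generation Hoveyda–Grubbs catalyst (10 mol%), 1,4-benzoquinone (20 mol%), toluene (1 mM), 80 °C, argon sparge
Reagents that add atoms: none
Why: Ring-closing metathesis of the two vinyl carbinols should close the ten-membered ring with the Z alkene, because an E alkene next to the Z-C4=C5 unit and the cis-fused lactone is more strained, and keeping the phosphonate on C11 leaves no acrylate-type alkene to divert the carbene into six- or seven-membered rings.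

Step 13
Reactants: 22 (the macrocyclic phosphonolactone); 23 formaldehyde
Product: 24 (3aR,4R,6R,7Z,9R,10Z,11aS)-6,9-dihydroxy-6,10-dimethyl-3-methylidene-2-oxo-2,3,3a,4,5,6,9,11a-octahydrocyclodeca[b]furan-4-yl (2E)-2-methylbut-2-enoate
Conditions: 37% aq. HCHO (10 equiv), K2CO3 (3 equiv), THF, 0 °C to rt
Reagents that add atoms: formaldehyde (23), C=O
Why: Horner–Wadsworth–Emmons methylenation of the α-phosphono lactone converges both C11 epimers on the exocyclic alkene under carbonate conditions that should spare the tiglate and the two free carbinols.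

**Compound list**
1 | (S)-2-methylglycidol, (2S)-(2-methyloxiran-2-yl)methanol | C[C@]1(CO)CO1 | starting material
2 | vinylmagnesium bromide | C=C[Mg]Br | starting material
3 | (2R)-2-methylpent-4-ene-1,2-diol | OC[C@](C)(O)CC=C | intermediate
4 | (2R)-2-hydroxy-2-methylpent-4-enal | O=C[C@](C)(O)CC=C | intermediate
5 | methyltriphenylphosphonium bromide | C[P+](c1ccccc1)(c1ccccc1)c1ccccc1.[Br-] | starting material
6 | (3R)-3-methylhexa-1,5-dien-3-ol | C=C[C@](C)(O)CC=C | intermediate
7 | (E)-crotonaldehyde | C/C=C/C=O | starting material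
8 | (2E,5R)-5-hydroxy-5-methylhepta-2,6-dienal | C=C[C@](C)(O)C/C=C/C=O | intermediate
9 | 1-propynylmagnesium bromide | CC#C[Mg]Br | starting material
10 | (3R,5E)-3-methyldeca-1,5-dien-8-yne-3,7-diol, both C7 epimers (C7 is C6 of the target) | C=C[C@](C)(O)C/C=C/C(O)C#CC | intermediate
11 | sodium cyclic alkenyl(dialkoxy)alanate from 10 (2,5-dihydro-1,2-oxaluminole; tertiary hydroxyl drawn free) | C=C[C@](C)(O)C/C=C/C1C=C(C)[Al-](OCCOC)(OCCOC)O1.[Na+] | intermediate
12 | (3R,5E,8Z)-9-iodo-3-methyldeca-1,5,8-triene-3,7-diol, both C7 epimers | C=C[C@](C)(O)C/C=C/C(O)/C=C(/C)I | intermediate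
13 | (3R,5R,6R,7R,8Z)-5,6-epoxy-9-iodo-3-methyldeca-1,8-diene-3,7-diol (erythro, trans-epoxide) | C=C[C@](C)(O)C[C@H]1O[C@@H]1[C@H](O)/C=C(/C)I | intermediate
14 | diethylphosphonoacetic acid | OC(=O)CP(=O)(OCC)OCC | starting material
15 | (3R,5R,6S,7S,8Z)-5,6-epoxy-3-hydroxy-9-iodo-3-methyldeca-1,8-dien-7-yl 2-(diethoxyphosphoryl)acetate (threo) | C=C[C@](C)(O)C[C@H]1O[C@@H]1[C@@H](OC(=O)CP(=O)(OCC)OCC)/C=C(/C)I | intermediate
16 | lithium enolate of 15 (carbanion on the phosphonoacetate carbon) | C=C[C@](C)(O)C[C@H]1O[C@@H]1[C@@H](OC(=O)[CH-]P(=O)(OCC)OCC)/C=C(/C)I.[Li+] | intermediate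
17 | diethyl {(4R,5R)-4-[(1R,3R)-1,3-dihydroxy-3-methylpent-4-en-1-yl]-5-[(1Z)-2-iodoprop-1-en-1-yl]-2-oxooxolan-3-yl}phosphonate (4,5-cis; C3 epimers) | CCOP(=O)(OCC)C1C(=O)O[C@@H](/C=C(/C)I)[C@H]1[C@H](O)C[C@@](C)(O)C=C | intermediate
18 | tigloyl chloride, (2E)-2-methylbut-2-enoyl chloride | ClC(=O)/C(C)=C/C | starting material
19 | (1R,3R)-1-{(2R,3R)-4-(diethoxyphosphoryl)-2-[(1Z)-2-iodoprop-1-en-1-yl]-5-oxooxolan-3-yl}-3-hydroxy-3-methylpent-4-en-1-yl (2E)-2-methylbut-2-enoate | CCOP(=O)(OCC)C1C(=O)O[C@@H](/C=C(/C)I)[C@H]1[C@H](OC(=O)/C(C)=C/C)C[C@@](C)(O)C=C | intermediate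
20 | acrolein | C=CC=O | starting material
21 | (1R,3R)-1-{(2S,3R)-4-(diethoxyphosphoryl)-2-[(1Z,3R)-3-hydroxy-2-methylpenta-1,4-dien-1-yl]-5-oxooxolan-3-yl}-3-hydroxy-3-methylpent-4-en-1-yl (2E)-2-methylbut-2-enoate | CCOP(=O)(OCC)C1C(=O)O[C@@H](/C=C(/C)[C@H](O)C=C)[C@H]1[C@H](OC(=O)/C(C)=C/C)C[C@@](C)(O)C=C | intermediate
22 | diethyl {(3aR,4R,6R,7Z,9R,10Z,11aS)-6,9-dihydroxy-6,10-dimethyl-4-{[(2E)-2-methylbut-2-enoyl]oxy}-2-oxo-2,3,3a,4,5,6,9,11a-octahydrocyclodeca[b]furan-3-yl}phosphonate (C3 epimers) | CCOP(=O)(OCC)C1C(=O)O[C@H]2/C=C(/C)[C@H](O)/C=C\[C@](C)(O)C[C@@H](OC(=O)/C(C)=C/C)[C@@H]12 | intermediate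
23 | formaldehyde | C=O | starting material
24 | (3aR,4R,6R,7Z,9R,10Z,11aS)-6,9-dihydroxy-6,10-dimethyl-3-methylidene-2-oxo-2,3,3a,4,5,6,9,11a-octahydrocyclodeca[b]furan-4-yl (2E)-2-methylbut-2-enoate | C=C1C(=O)O[C@H]2/C=C(/C)[C@H](O)/C=C\[C@](C)(O)C[C@@H](OC(=O)/C(C)=C/C)[C@@H]12 | target

Total steps: 13. Longest linear sequence: 13.

**Steps most likely to fail**

Step 9 (proposed new method). What may go wrong: the enolate closes through its ester carbonyl oxygen instead of carbon, the epoxide opens at C8 to a six-membered lactone, or the ester does not reach the s-cis rotamer and nothing closes. The fallback keeps the stereospecific SN2 logic but removes the ester from the ring-forming tether, using the known cyclisation of a non-enolate, heteroatom-stabilised carbanion onto an epoxide. It sets out from 13. Mitsunobu inversion with chloroacetic acid gives the chloroacetate F1, and brief methanolysis (K2CO3, MeOH, 0 °C) gives the threo epoxy alcohol F2. Acetal exchange with diethyl (2,2-diethoxyethyl)phosphonate (TMSOTf, 2,4,6-collidine, CH2Cl2) gives the mixed acetal F3, in which C12 is an sp3 acetal carbon. The lithiated phosphonate (LiN(iPr)2, 2.2 equiv, THF, −78 to 0 °C) then closes 5-exo-tet at C7 with the same inversion to the 2-ethoxyoxolane F4. Mild aqueous acid gives the lactol F5, and Ag2CO3 on Celite oxidises the lactol in the presence of the secondary alcohol, which comes back to the route at 17.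

Step 12. What may go wrong: cross-metathesis oligomerisation outruns the ten-membered closure, the ring closes to the E alkene, or ruthenium hydrides isomerise the allylic alcohols. The fallback changes the ring that metathesis has to close. It sets out from 21: tBu2Si(OTf)2 with 2,6-lutidine at high dilution bridges O3 and O10 to give the eleven-membered silylene acetal F7. Metathesis then closes a seven-membered dioxasilepine, in which the new alkene can only be Z and which holds the two vinyl groups together, giving the bicyclic silylene F8. HF·pyridine removes the silylene and the route is rejoined at 22.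

Step 11. What may go wrong: poor facial selectivity at the aldehyde, so that both C3 epimers form, or protonation of the alkenylchromium by the acidic phosphonolactone. The fallback sets C3 by a ketone reduction whose sense can be predicted. It sets out from 19: carbonylative Stille coupling with tributyl(vinyl)stannane (Pd(PPh3)4, CO 1 atm, THF, 50 °C) gives the cross-conjugated dienone F6. Corey–Bakshi–Shibata reduction with the (S)-2-methyl oxazaborolidine and catecholborane at −78 °C, in which the α-methyl-branched alkenyl group acts as the large and the vinyl group as the small substituent, should give the 3R alcohol and comes back to the route at 21.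

**Further compounds**
F1 | step 9 | (3R,5R,6S,7S,8Z)-5,6-epoxy-3-hydroxy-9-iodo-3-methyldeca-1,8-dien-7-yl chloroacetate | C=C[C@](C)(O)C[C@H]1O[C@@H]1[C@@H](OC(=O)CCl)/C=C(/C)I
F2 | step 9 | (3R,5R,6R,7S,8Z)-5,6-epoxy-9-iodo-3-methyldeca-1,8-diene-3,7-diol (threo) | C=C[C@](C)(O)C[C@H]1O[C@@H]1[C@@H](O)/C=C(/C)I
F3 | step 9 | mixed ethyl acetal of F2 at the C7 hydroxyl with (diethoxyphosphoryl)acetaldehyde | C=C[C@](C)(O)C[C@H]1O[C@@H]1[C@@H](OC(OCC)CP(=O)(OCC)OCC)/C=C(/C)I
F4 | step 9 | diethyl {(4R,5R)-4-[(1R,3R)-1,3-dihydroxy-3-methylpent-4-en-1-yl]-2-ethoxy-5-[(1Z)-2-iodoprop-1-en-1-yl]oxolan-3-yl}phosphonate | CCOC1O[C@@H](/C=C(/C)I)[C@@H]([C@H](O)C[C@@](C)(O)C=C)C1P(=O)(OCC)OCC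
F5 | step 9 | diethyl {(4R,5R)-4-[(1R,3R)-1,3-dihydroxy-3-methylpent-4-en-1-yl]-2-hydroxy-5-[(1Z)-2-iodoprop-1-en-1-yl]oxolan-3-yl}phosphonate | OC1O[C@@H](/C=C(/C)I)[C@@H]([C@H](O)C[C@@](C)(O)C=C)C1P(=O)(OCC)OCC
F6 | step 11 | (1R,3R)-1-{(2S,3R)-4-(diethoxyphosphoryl)-2-[(1Z)-2-methyl-3-oxopenta-1,4-dien-1-yl]-5-oxooxolan-3-yl}-3-hydroxy-3-methylpent-4-en-1-yl (2E)-2-methylbut-2-enoate | CCOP(=O)(OCC)C1C(=O)O[C@@H](/C=C(/C)C(=O)C=C)[C@H]1[C@H](OC(=O)/C(C)=C/C)C[C@@](C)(O)C=C
F7 | step 12 | O3,O10-di-tert-butylsilylene acetal of 21 (eleven-membered ring) | CCOP(=O)(OCC)C1C(=O)O[C@H]2/C=C(/C)[C@@H](C=C)O[Si](C(C)(C)C)(C(C)(C)C)O[C@@](C)(C=C)C[C@@H](OC(=O)/C(C)=C/C)[C@@H]12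
F8 | step 12 | O3,O10-di-tert-butylsilylene acetal of 22 (Z alkene in a seven-membered dioxasilepine) | CCOP(=O)(OCC)C1C(=O)O[C@H]2/C=C(/C)[C@H]3/C=C\[C@](C)(O[Si](C(C)(C)C)(C(C)(C)C)O3)C[C@@H](OC(=O)/C(C)=C/C)[C@@H]12
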